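## Structural features

The target is an unsymmetrical benzil. Its 1,2-dione joins a 4-hydroxyphenyl ring to C6 of a 2,2-dimethyl-2H-chromene. Ring A, the benzene ring of the chromene, carries no hydrogen: C4a and C8a belong to the pyran, C5 bears a hydroxyl hydrogen-bonded to the C6 carbonyl, C7 bears a methoxy group and C8 a prenyl group. Three oxygens (C5, C7, C8a) therefore alternate with three different carbon substituents (C4a, C6, C8) in a fully differentiated phloroglucinol pattern. There is no stereocentre. The fragile groups are the prenyl and chromene olefins (acid, electrophiles, oxidants) and the 1,2-dione (strong base, 1,2-diamines, light). The real difficulty is regiochemical, because substitution of a phloroglucinol nucleus does not readily tell the three oxygens or the three ring carbons apart. The key step uses the fact that C5–C4a–C8a–C8 is a 1,3-dioxygenated four-carbon unit with the prenyl group at one end. That unit is the silyl dienol ether of an α′-prenylated 3-alkoxycyclohexenone, whose two remaining CH2 groups can leave as ethylene. C6 and C7 (acyl and methoxy) are supplied together as a two-carbon alkyne.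

## Logic of the disconnections

18 to 17. The C5 oxygen–benzyl bond, the aryl oxygen–CH2OMe bond and the two ketal C–OMe bonds are cut. This keeps the chelating phenol, the acidic phenol and the second carbonyl masked until the end. All three groups are acid-labile, so one operation removes them. The forward step needs an acid medium that spares the prenyl and chromene olefins.

17 to 14 and 15. The O1–C2 and C4–C4a bonds of the pyran are cut. In 14 only one phenol is free and only one ring carbon carries hydrogen, so the annulation has a single possible outcome. The cut removes one ring and five carbons. The forward step must bring a condensation to a ring position flanked by two oxygen substituents without disturbing the ketal or the ethers.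

14 to 6 and 11. The C5–C6 and C7–C8 bonds are cut and an ethano bridge is restored across C5 and C8. This divides the hexasubstituted ring into a four-carbon diene and a two-carbon alkyne, and every substituent has its place before the ring exists. The gain is ring A with all six substituents. The forward step needs a push–pull alkyne to act as dienophile with the right orientation, and both partners to survive the temperature at which ethylene leaves.

6 to 5, then to 3 and 4. The O–Si bond is cut, then the bond between the ring and the prenyl CH2. Kinetic α′-alkylation of a vinylogous ester places the prenyl group at a defined carbon. The forward steps need two successive kinetic deprotonations at the same carbon and strict exclusion of water from the silyl dienol ether.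

3 to 1 and 2. The vinylic C–O bond is cut. The forward step must alkylate the dione on oxygen and not on C2.

11 to 10. The bond between the alkyne and the carbonyl carbon is cut. An N-methoxy-N-methylamide stops at the ketone stage. The forward step needs a methoxyalkynyl anion made in the flask and a work-up that keeps amines and acid away from the product.

10 to 9, 8 and 7. These are functional-group changes on one carbon chain: amide from ester, aryl acetal ether from phenol, ketal ester from keto acid. The order is dictated by the one acid step (ketal formation), which must come before the acid-labile ether is attached.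

## Other disconnections considered

Alternative 1: Ring A is cut at C8–C8a and C6–C7, and the dione is carried as a diarylalkyne. In the forward step cyclobutenone A1 and methoxyalkyne A2 are heated together. Four-electron ring opening gives a vinylketene, the ynol ether adds in a regioselective [2+2] reaction, and a second ring opening and a six-electron closure deliver phenol A3. A3 has C8a–OH free, C5 silylated, C7 methylated and C8 prenylated.
- In its favour: this benzannulation is established for alkoxyalkynes, so the ring-forming step has no untested partner. On that point it is better than the chosen plan. It also runs at lower temperature.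
- Equal: the three oxygens emerge differentiated, as in the chosen plan.
- Against: A1, a 2-alkynyl-3-silyloxycyclobutenone, has no short preparation, and A2 is volatile and acid-sensitive. After annulation the alkyne must be oxidised to the dione beside the prenyl and chromene olefins. The ortho-alkynyl phenol that appears once the silyl group is removed can cyclise to a 2-arylbenzofuran.
- Step economy: the chosen plan is shorter, since A1 and the late oxidation add several operations.

Alternative 2: Both bonds flanking the dione are cut (C6–CO and CO–aryl), and ring A comes from an aromatic precursor. In the forward step aryllithium A5, made from bromide A4 by bromine–lithium exchange, adds once to the oxalyl equivalent A6. The tetrahedral adduct persists, aryllithium A7 adds to the second amide carbonyl, and aqueous work-up releases the protected dione A8.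
- In its favour: it is the most convergent plan, the dione appears at the right oxidation level without a ketal, and each event is ordinary carbonyl addition. In operations after fragment union it is better than the chosen plan.
- Equal: the last step is an acid deprotection beside a chromene, the same liability as in the chosen plan.
- Against: A4 must already hold four different substituents in the right order on a phloroglucinol nucleus, so the central regiochemical problem is moved to aromatic substitution and not removed. A5 is flanked by two ortho substituents, and clean mono-addition is needed to avoid symmetrical diketones.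
- Step economy: equal or slightly better only if A4 can be reached in about six steps. In regiochemical certainty the chosen plan is stronger.

Alternative 3: Ring A is cut at C4a–C5 and traced to a 2-pyranone. In the forward step Mg(OMe)2 in methanol opens pyranone A9 at the lactone carbonyl. The carbanion of the former 6-methyl group then condenses onto the resulting ester, and enolisation gives acylphloroglucinol A10 with both C5–OH and C8a–OH free.
- In its favour: ring A needs no protecting group, which saves the benzyl ether and its removal. On that point it is better than the chosen plan. The closure is ionic, templated by magnesium and run near room temperature.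
- Against: A9 needs a prenyl group at C5 of the pyranone, where direct C-alkylation does not go, so the pyranone must be assembled with the prenyl group in place. Methoxide can also attack the vinylogous positions. The carbanion can choose the side-chain ketone (aldol) over the ester and give an isomeric arene. The later pyran annulation meets two phenols and depends on chelation of C5–OH to direct closure to the C8a oxygen, where the chosen plan offers a single phenol.
- Step economy: about equal.

Key step: step 8

Remarks on the chemistry:
- "Prenyl" means 3-methylbut-2-en-1-yl, and chromene numbering is used for ring A throughout.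
- The dienophile 11 is named by lowest locants as a but-3-yn-2-one.
- 5 and 12 contain stereocentres, are racemic, and lose those centres in later steps. The target has none.
- Assumption: 14 and 17 are benzil monoketals, a class that fragments under ultraviolet light, so they are handled in amber glassware.

## Route

Step 1
Reactants: 1 cyclohexane-1,3-dione; 2 4-methoxybenzyl alcohol
Product: 3 3-[(4-methoxyphenyl)methoxy]cyclohex-2-en-1-one
Conditions: PPh3, DIAD, THF, 0 °C → rt
Reagents that add atoms: none
Why: Mitsunobu O-alkylation; the dione is acidic enough to protonate the betaine, and its enolate attacks the oxyphosphonium ion of 2 through oxygen, which avoids the acid conditions under which 2 self-condenses.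

Step 2
Reactants: 3 3-[(4-methoxyphenyl)methoxy]cyclohex-2-en-1-one; 4 1-bromo-3-methylbut-2-ene
Product: 5 3-[(4-methoxyphenyl)methoxy]-6-(3-methylbut-2-en-1-yl)cyclohex-2-en-1-one (racemic)
Conditions: LiN(iPr)2, THF, −78 °C; then 4, −78 → −20 °C
Reagents that add atoms: none
Why: Stork–Danheiser kinetic α′-alkylation; the amide base removes the C6 proton faster than the γ proton and the allylic bromide alkylates the enolate at carbon. The new centre is racemic and is flattened in step 3.

Step 3
Reactants: 5 3-[(4-methoxyphenyl)methoxy]-6-(3-methylbut-2-en-1-yl)cyclohex-2-en-1-one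
Product: 6 1-(4-methoxybenzyloxy)-4-(3-methylbut-2-en-1-yl)-3-(trimethylsilyloxy)cyclohexa-1,3-diene
Conditions: LiN(iPr)2, THF, −78 °C; TMSCl, −78 → 0 °C; pentane, filtration under argon, used crude
Reagents that add atoms: chlorotrimethylsilane, C[Si](C)(C)Cl
Why: a second kinetic α′-deprotonation gives the cross-conjugated dienolate, and O-silylation traps it as the 1-alkoxy-3-silyloxy diene with the prenyl group on a diene terminus.

Step 4
Reactants: 7 (4-hydroxyphenyl)glyoxylic acid
Product: 8 methyl 2-(4-hydroxyphenyl)-2,2-dimethoxyacetate
Conditions: HC(OMe)3, MeOH, H2SO4 (cat.), 65 °C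
Reagents that add atoms: trimethyl orthoformate, COC(OC)OC; methanol, CO
Why: Fischer esterification and acid-catalysed ketalisation in one pot, with the orthoformate removing water. The para hydroxyl stabilises the oxocarbenium ion on the way to the ketal.

Step 5
Reactants: 8 methyl 2-(4-hydroxyphenyl)-2,2-dimethoxyacetate
Product: 9 methyl 2,2-dimethoxy-2-[4-(methoxymethoxy)phenyl]acetate
Conditions: MOMCl, iPr2NEt, CH2Cl2, 0 °C → rt
Reagents that add atoms: chloromethyl methyl ether, COCCl
Why: O-alkylation of the phenol under basic conditions, which leave the ketal untouched.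

Step 6
Reactants: 9 methyl 2,2-dimethoxy-2-[4-(methoxymethoxy)phenyl]acetate
Product: 10 N,2,2-trimethoxy-2-[4-(methoxymethoxy)phenyl]-N-methylacetamide
Conditions: MeNH(OMe)·HCl, iPrMgCl, THF, −20 → 0 °C
Reagents that add atoms: N,O-dimethylhydroxylamine hydrochloride, CNOC.Cl
Why: aminolysis of the ester by the magnesium amide (Weinreb amide formation); the two α-oxygens activate the ester inductively and offset the hindrance of the quaternary carbon.

Step 7
Reactants: 10 N,2,2-trimethoxy-2-[4-(methoxymethoxy)phenyl]-N-methylacetamide
Product: 11 1,1,4-trimethoxy-1-[4-(methoxymethoxy)phenyl]but-3-yn-2-one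
Conditions: ClCH2CH(OMe)2, LiNEt2 (from Et2NH, n-BuLi), THF, 0 °C; then 10, −78 → −40 °C; AcOH, −78 °C; pH 7 buffer
Reagents that add atoms: lithium methoxyacetylide, COC#C[Li], made in the flask from 2-chloro-1,1-dimethoxyethane, COC(OC)CCl
Why: double elimination of the chloroacetal gives the alkoxyacetylide, which adds once to the Weinreb amide because the chelated tetrahedral adduct survives until the quench. Acid is added cold so that the released amines are protonated before the ynone is exposed.

Step 8
Reactants: 6 1-(4-methoxybenzyloxy)-4-(3-methylbut-2-en-1-yl)-3-(trimethylsilyloxy)cyclohexa-1,3-diene; 11 1,1,4-trimethoxy-1-[4-(methoxymethoxy)phenyl]but-3-yn-2-one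
Product: 14 1-[4-hydroxy-2-methoxy-6-(4-methoxybenzyloxy)-3-(3-methylbut-2-en-1-yl)phenyl]-2,2-dimethoxy-2-[4-(methoxymethoxy)phenyl]ethan-1-one, via bicyclo[2.2.2]octadiene adduct 12 (not isolated), via aryl trimethylsilyl ether 13 (not isolated)
Conditions: 6 (1.5 equiv), o-xylene, sealed tube, 110 → 150 °C; then K2CO3 (cat.), MeOH, 0 °C
Reagents that add atoms: none
Why: Proposed new method: the closest known reaction type is the Alder–Rickert synthesis, in which a 1,3-dioxygenated cyclohexa-1,3-diene adds an alkynyl ketone or ester and the bridged adduct then expels ethylene; the element not yet shown is a dienophile whose β-carbon carries an alkoxy group. Mechanistic reasoning: the two oxygen donors of 6 raise its HOMO and place the largest coefficient on the prenyl-bearing terminus, while the carbonyl of 11, helped inductively by the neighbouring ketal oxygens, keeps the largest LUMO coefficient on the methoxy-bearing β-carbon, so the methoxy donor should lower the rate but not reverse the polarisation. A concerted but strongly asynchronous [4+2] transition state is expected, the bond from the prenyl terminus to the β-carbon (C8–C7) running ahead of the bond from the benzyloxy terminus to the α-carbon (C5–C6). Ring A is closed by this intermolecular [4+2] cycloaddition, which gives adduct 12; a retro-[4+2] reaction then releases ethylene, pulled by aromatisation, to give 13, and carbonate-catalysed methanolysis frees phenol 14. No stereocentre remains in 14, since the two bridgehead centres of racemic 12 vanish with the ethano bridge. The selectivity needed is regiochemical (prenyl next to methoxy, acyl next to benzyloxy) and is secured by the matched polarisation, the other orientation pairing the two nucleophilic carbons. A methoxyalkyne has no β-hydrogen and cannot undergo the retro-ene fragmentation to a ketene that limits ethoxyalkynes on heating, and the unactivated prenyl olefin should not compete as a dienophile.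

Step 9
Reactants: 14 1-[4-hydroxy-2-methoxy-6-(4-methoxybenzyloxy)-3-(3-methylbut-2-en-1-yl)phenyl]-2,2-dimethoxy-2-[4-(methoxymethoxy)phenyl]ethan-1-one; 15 3-methylbut-2-enal
Product: 17 2,2-dimethoxy-1-[7-methoxy-5-(4-methoxybenzyloxy)-2,2-dimethyl-8-(3-methylbut-2-en-1-yl)-2H-chromen-6-yl]-2-[4-(methoxymethoxy)phenyl]ethan-1-one, via ortho-quinone methide 16 (not isolated)
Conditions: 15 (3 equiv), ethylenediammonium diacetate (20 mol %), toluene, 110 °C
Reagents that add atoms: none
Why: amine-salt-catalysed chromene annulation (Knoevenagel-type condensation, then oxa-6π-electrocyclisation); the iminium ion of 15 is attacked by the only hydrogen-bearing ring carbon, which lies ortho to the free phenol and is activated by three oxygens. Loss of the amine gives 16, which closes onto the only free oxygen.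

Step 10
Reactants: 17 2,2-dimethoxy-1-[7-methoxy-5-(4-methoxybenzyloxy)-2,2-dimethyl-8-(3-methylbut-2-en-1-yl)-2H-chromen-6-yl]-2-[4-(methoxymethoxy)phenyl]ethan-1-one
Product: 18 1-[5-hydroxy-7-methoxy-2,2-dimethyl-8-(3-methylbut-2-en-1-yl)-2H-chromen-6-yl]-2-(4-hydroxyphenyl)ethane-1,2-dione
Conditions: 3 M aq. HCl, MeOH–THF, 45 °C, dark
Reagents that add atoms: water, O
Why: acid-catalysed cleavage of the 4-methoxybenzyl ether (aided by the ortho carbonyl), of the methoxymethyl ether and of the ketal in one operation, with methanol trapping the benzylic and methoxymethyl cations so that they cannot alkylate the olefins. No phenol sits next to the prenyl group, so acid-induced chroman formation has no partner.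

## Compound list

1 | cyclohexane-1,3-dione | O=C1CCCC(=O)C1 | starting material
2 | 4-methoxybenzyl alcohol | COc1ccc(CO)cc1 | starting material
3 | 3-[(4-methoxyphenyl)methoxy]cyclohex-2-en-1-one | COc1ccc(COC2=CC(=O)CCC2)cc1 | intermediate
4 | 1-bromo-3-methylbut-2-ene | CC(C)=CCBr | starting material
5 | 3-[(4-methoxyphenyl)methoxy]-6-(3-methylbut-2-en-1-yl)cyclohex-2-en-1-one (racemic) | COc1ccc(COC2=CC(=O)C(CC=C(C)C)CC2)cc1 | intermediate
6 | 1-(4-methoxybenzyloxy)-4-(3-methylbut-2-en-1-yl)-3-(trimethylsilyloxy)cyclohexa-1,3-diene | COc1ccc(COC2=CC(O[Si](C)(C)C)=C(CC=C(C)C)CC2)cc1 | intermediate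
7 | (4-hydroxyphenyl)glyoxylic acid | OC(=O)C(=O)c1ccc(O)cc1 | starting material
8 | methyl 2-(4-hydroxyphenyl)-2,2-dimethoxyacetate | COC(=O)C(OC)(OC)c1ccc(O)cc1 | intermediate
9 | methyl 2,2-dimethoxy-2-[4-(methoxymethoxy)phenyl]acetate | COC(=O)C(OC)(OC)c1ccc(OCOC)cc1 | intermediate
10 | N,2,2-trimethoxy-2-[4-(methoxymethoxy)phenyl]-N-methylacetamide | CON(C)C(=O)C(OC)(OC)c1ccc(OCOC)cc1 | intermediate
11 | 1,1,4-trimethoxy-1-[4-(methoxymethoxy)phenyl]but-3-yn-2-one | COC#CC(=O)C(OC)(OC)c1ccc(OCOC)cc1 | intermediate
12 | 1-[3-methoxy-1-(4-methoxybenzyloxy)-4-(3-methylbut-2-en-1-yl)-5-(trimethylsilyloxy)bicyclo[2.2.2]octa-2,5-dien-2-yl]-2,2-dimethoxy-2-[4-(methoxymethoxy)phenyl]ethan-1-one (racemic) | COc1ccc(COC23CCC(CC=C(C)C)(C(OC)=C2C(=O)C(OC)(OC)c2ccc(OCOC)cc2)C(O[Si](C)(C)C)=C3)cc1 | intermediate (not isolated)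
13 | 1-[2-methoxy-6-(4-methoxybenzyloxy)-3-(3-methylbut-2-en-1-yl)-4-(trimethylsilyloxy)phenyl]-2,2-dimethoxy-2-[4-(methoxymethoxy)phenyl]ethan-1-one | COc1c(CC=C(C)C)c(O[Si](C)(C)C)cc(OCc2ccc(OC)cc2)c1C(=O)C(OC)(OC)c1ccc(OCOC)cc1 | intermediate (not isolated)
14 | 1-[4-hydroxy-2-methoxy-6-(4-methoxybenzyloxy)-3-(3-methylbut-2-en-1-yl)phenyl]-2,2-dimethoxy-2-[4-(methoxymethoxy)phenyl]ethan-1-one | COc1c(CC=C(C)C)c(O)cc(OCc2ccc(OC)cc2)c1C(=O)C(OC)(OC)c1ccc(OCOC)cc1 | intermediate
15 | 3-methylbut-2-enal | CC(C)=CC=O | starting material
16 | 1-[6-methoxy-2-(4-methoxybenzyloxy)-5-(3-methylbut-2-en-1-yl)-3-(3-methylbut-2-en-1-ylidene)-4-oxocyclohexa-1,5-dien-1-yl]-2,2-dimethoxy-2-[4-(methoxymethoxy)phenyl]ethan-1-one (ortho-quinone methide, olefin geometry not defined) | O=C1C(=CC=C(C)C)C(OCc2ccc(OC)cc2)=C(C(=O)C(OC)(OC)c2ccc(OCOC)cc2)C(OC)=C1CC=C(C)C | intermediate (not isolated)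
17 | 2,2-dimethoxy-1-[7-methoxy-5-(4-methoxybenzyloxy)-2,2-dimethyl-8-(3-methylbut-2-en-1-yl)-2H-chromen-6-yl]-2-[4-(methoxymethoxy)phenyl]ethan-1-one | COc1c(CC=C(C)C)c2OC(C)(C)C=Cc2c(OCc2ccc(OC)cc2)c1C(=O)C(OC)(OC)c1ccc(OCOC)cc1 | intermediate
18 | 1-[5-hydroxy-7-methoxy-2,2-dimethyl-8-(3-methylbut-2-en-1-yl)-2H-chromen-6-yl]-2-(4-hydroxyphenyl)ethane-1,2-dione | COc1c(CC=C(C)C)c2c(c(O)c1C(=O)C(=O)c1ccc(O)cc1)C=CC(C)(C)O2 | target

## Step count and least certain steps

Total: 10 steps. Longest linear sequence: 7 steps (steps 4 to 10, from 7). The diene arm (steps 1 to 3) joins at step 8.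

Step 8 (key step, Proposed new method).
- What may go wrong: the methoxy donor raises the LUMO of 11, so the cycloaddition may be slow. At the temperature then needed, 6 can be lost by adventitious hydrolysis or by [1,5]-hydrogen shifts that move the diene to positions from which a different bridge would be expelled. 11 can oligomerise, or be attacked at the ketone in a Mukaiyama-type addition.
- Fallback (known chemistry): it sets out from 10 and 6 and returns at 14. The ring oxygen at C7 is introduced after the ring is made, so the dienophile belongs to the known haloalkynyl carbonyl class.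
- Addition of HC≡CMgBr to 10 (THF, 0 °C, acidic quench) gives the terminal ynone 1,1-dimethoxy-1-[4-(methoxymethoxy)phenyl]but-3-yn-2-one F1.
- NBS with AgNO3 (cat.) in acetone converts F1 into the bromoalkynone 4-bromo-1,1-dimethoxy-1-[4-(methoxymethoxy)phenyl]but-3-yn-2-one F2. Bromine is an inductive acceptor and leaves the β-carbon electrophilic.
- Heating F2 with 6 in toluene (80 → 130 °C) gives the bridged bromo adduct F3, which loses ethylene to the aryl silyl ether F4. K2CO3 in MeOH then frees the bromophenol 1-[2-bromo-4-hydroxy-6-(4-methoxybenzyloxy)-3-(3-methylbut-2-en-1-yl)phenyl]-2,2-dimethoxy-2-[4-(methoxymethoxy)phenyl]ethan-1-one F5.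
- Ullmann-type methoxylation of F5 (CuI, 3,4,7,8-tetramethyl-1,10-phenanthroline, Cs2CO3, MeOH, toluene, 110 °C), assisted by the ortho carbonyl, gives 14.

Step 7.
- What may go wrong: diethylamine and N,O-dimethylhydroxylamine, released when the tetrahedral adduct collapses, can add in conjugate fashion to the new ynone. The ynol ether can hydrate to a β-keto ester if the quench is too acidic or too slow. Generation of the acetylide can be incomplete.
- Fallback: it sets out from 10 and returns at 11. The carbonyl is formed by oxidation, so no Michael acceptor is present while amines are.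
- Reduction of 10 with iBu2AlH (THF, −78 °C) gives the aldehyde 2,2-dimethoxy-2-[4-(methoxymethoxy)phenyl]acetaldehyde F6.
- Addition of lithium methoxyacetylide at −78 °C gives the propargylic alcohol 1,1,4-trimethoxy-1-[4-(methoxymethoxy)phenyl]but-3-yn-2-ol F7 (racemic).
- Neutral oxidation with MnO2 in CH2Cl2 gives 11.

Step 10.
- What may go wrong: protonation of the electron-rich chromene olefin or of the prenyl olefin (methanol addition, dimerisation) may compete, because the α-keto ketal and the aryl methoxymethyl ether hydrolyse slowly.
- Fallback: it sets out from 14 and returns at 18. The order is reversed so that no chromene meets acid.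
- 14 is deprotected with the same aqueous methanolic HCl at room temperature to the triol 1-[4,6-dihydroxy-2-methoxy-3-(3-methylbut-2-en-1-yl)phenyl]-2-(4-hydroxyphenyl)ethane-1,2-dione F8.
- F8 is then annulated with 15 in pyridine at 110 °C. Closure should fall on the C8a oxygen because the C5 hydroxyl is tied up in the hydrogen bond to the carbonyl. A diamine catalyst is avoided because it would condense with the free dione.

Step 9.
- What may go wrong: the phenol lies para to the acyl group and the reacting carbon is flanked by two oxygen substituents, so condensation may be slow and self-condensation of 15 may take over.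
- Fallback: it sets out from 14 and returns at 17.
- O-Alkylation with 3-chloro-3-methylbut-1-yne (K2CO3, KI, CuI (cat.), acetone) gives the aryl propargyl ether 2,2-dimethoxy-1-[2-methoxy-6-(4-methoxybenzyloxy)-4-(2-methylbut-3-yn-2-yloxy)-3-(3-methylbut-2-en-1-yl)phenyl]-2-[4-(methoxymethoxy)phenyl]ethan-1-one F9.
- Heating F9 in N,N-diethylaniline at 160 °C brings about propargyl Claisen rearrangement to the only free ortho carbon, a [1,5]-hydrogen shift and oxa-6π-closure to 17.

Step 1.
- What may go wrong: alkylation at C2 of the dione may compete with O-alkylation, since the 4-methoxybenzyl oxyphosphonium ion has carbocation character.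
- Fallback: it sets out from 1 and returns at 3, with the polarity reversed.
- (COCl)2 with DMF (cat.) in CH2Cl2 converts 1 into 3-chlorocyclohex-2-en-1-one F10.
- The sodium alkoxide of 2 (NaH, THF, 0 °C) displaces chloride from F10 by addition–elimination to give 3.

## Further compounds

F1 | step 8 | 1,1-dimethoxy-1-[4-(methoxymethoxy)phenyl]but-3-yn-2-one | C#CC(=O)C(OC)(OC)c1ccc(OCOC)cc1
F2 | step 8 | 4-bromo-1,1-dimethoxy-1-[4-(methoxymethoxy)phenyl]but-3-yn-2-one | BrC#CC(=O)C(OC)(OC)c1ccc(OCOC)cc1
F3 | step 8 | 1-[3-bromo-1-(4-methoxybenzyloxy)-4-(3-methylbut-2-en-1-yl)-5-(trimethylsilyloxy)bicyclo[2.2.2]octa-2,5-dien-2-yl]-2,2-dimethoxy-2-[4-(methoxymethoxy)phenyl]ethan-1-one (racemic) | COc1ccc(COC23CCC(CC=C(C)C)(C(Br)=C2C(=O)C(OC)(OC)c2ccc(OCOC)cc2)C(O[Si](C)(C)C)=C3)cc1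
F4 | step 8 | 1-[2-bromo-6-(4-methoxybenzyloxy)-3-(3-methylbut-2-en-1-yl)-4-(trimethylsilyloxy)phenyl]-2,2-dimethoxy-2-[4-(methoxymethoxy)phenyl]ethan-1-one | COc1ccc(COc2cc(O[Si](C)(C)C)c(CC=C(C)C)c(Br)c2C(=O)C(OC)(OC)c2ccc(OCOC)cc2)cc1
F5 | step 8 | 1-[2-bromo-4-hydroxy-6-(4-methoxybenzyloxy)-3-(3-methylbut-2-en-1-yl)phenyl]-2,2-dimethoxy-2-[4-(methoxymethoxy)phenyl]ethan-1-one | COc1ccc(COc2cc(O)c(CC=C(C)C)c(Br)c2C(=O)C(OC)(OC)c2ccc(OCOC)cc2)cc1
F6 | step 7 | 2,2-dimethoxy-2-[4-(methoxymethoxy)phenyl]acetaldehyde | O=CC(OC)(OC)c1ccc(OCOC)cc1
F7 | step 7 | 1,1,4-trimethoxy-1-[4-(methoxymethoxy)phenyl]but-3-yn-2-ol (racemic) | COC#CC(O)C(OC)(OC)c1ccc(OCOC)cc1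
F8 | step 10 | 1-[4,6-dihydroxy-2-methoxy-3-(3-methylbut-2-en-1-yl)phenyl]-2-(4-hydroxyphenyl)ethane-1,2-dione | COc1c(CC=C(C)C)c(O)cc(O)c1C(=O)C(=O)c1ccc(O)cc1
F9 | step 9 | 2,2-dimethoxy-1-[2-methoxy-6-(4-methoxybenzyloxy)-4-(2-methylbut-3-yn-2-yloxy)-3-(3-methylbut-2-en-1-yl)phenyl]-2-[4-(methoxymethoxy)phenyl]ethan-1-one | COc1c(CC=C(C)C)c(OC(C)(C)C#C)cc(OCc2ccc(OC)cc2)c1C(=O)C(OC)(OC)c1ccc(OCOC)cc1
F10 | step 1 | 3-chlorocyclohex-2-en-1-one | ClC1=CC(=O)CCC1
A1 | alternative 1 | 2-{[4-(methoxymethoxy)phenyl]ethynyl}-3-[tri(propan-2-yl)silyloxy]cyclobut-2-en-1-one | O=C1CC(O[Si](C(C)C)(C(C)C)C(C)C)=C1C#Cc1ccc(OCOC)cc1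
A2 | alternative 1 | 1-methoxy-5-methylhex-4-en-1-yne | COC#CCC=C(C)C
A3 | alternative 1 | 3-methoxy-4-{[4-(methoxymethoxy)phenyl]ethynyl}-2-(3-methylbut-2-en-1-yl)-5-[tri(propan-2-yl)silyloxy]phenol | COc1c(CC=C(C)C)c(O)cc(O[Si](C(C)C)(C(C)C)C(C)C)c1C#Cc1ccc(OCOC)cc1
A4 | alternative 2 | 6-bromo-7-methoxy-5-(methoxymethoxy)-2,2-dimethyl-8-(3-methylbut-2-en-1-yl)-2H-chromene | COCOc1c(Br)c(OC)c(CC=C(C)C)c2OC(C)(C)C=Cc12
A5 | alternative 2 | [7-methoxy-5-(methoxymethoxy)-2,2-dimethyl-8-(3-methylbut-2-en-1-yl)-2H-chromen-6-yl]lithium | [Li]c1c(OCOC)c2C=CC(C)(C)Oc2c(CC=C(C)C)c1OC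
A6 | alternative 2 | 1,4-dimethylpiperazine-2,3-dione | CN1CCN(C)C(=O)C1=O
A7 | alternative 2 | [4-(methoxymethoxy)phenyl]lithium | [Li]c1ccc(OCOC)cc1
A8 | alternative 2 | 1-[7-methoxy-5-(methoxymethoxy)-2,2-dimethyl-8-(3-methylbut-2-en-1-yl)-2H-chromen-6-yl]-2-[4-(methoxymethoxy)phenyl]ethane-1,2-dione | COCOc1c(C(=O)C(=O)c2ccc(OCOC)cc2)c(OC)c(CC=C(C)C)c2OC(C)(C)C=Cc12
A9 | alternative 3 | 3-{2,2-dimethoxy-2-[4-(methoxymethoxy)phenyl]acetyl}-4-methoxy-6-methyl-5-(3-methylbut-2-en-1-yl)-2H-pyran-2-one | COc1c(CC=C(C)C)c(C)oc(=O)c1C(=O)C(OC)(OC)c1ccc(OCOC)cc1
A10 | alternative 3 | 1-[4,6-dihydroxy-2-methoxy-3-(3-methylbut-2-en-1-yl)phenyl]-2,2-dimethoxy-2-[4-(methoxymethoxy)phenyl]ethan-1-one | COc1c(CC=C(C)C)c(O)cc(O)c1C(=O)C(OC)(OC)c1ccc(OCOC)cc1
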